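(The numbers are invented; the flask was simulated.)

Late in the run of this flask I expected two end products, and I asked how the starting material would divide between them.

starting material 0.39 M; partner 1.20 equiv; free catalyst 2 mol% (in portions, 3); second catalyst 0.1 mol%; time 15 d; the portions of free catalyst follow each other after 50 min, the first at the start

    starting material + free catalyst ⇌ free catalyst + open intermediate (K1 = 0.33, k1 = 230 L mol⁻¹ h⁻¹)
    second catalyst + open intermediate ⇌ catalyst intermediate (K2 = 74 L mol⁻¹, k2 = 830 L mol⁻¹ h⁻¹)
    partner + catalyst intermediate → second catalyst + target (k3 = 15 L mol⁻¹ h⁻¹)
    starting material + partner → uncatalysed product (k4 = 0.29 L mol⁻¹ h⁻¹)

* how much target there is at 15 d, in percent of the starting material charged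
* how much uncatalysed product there is at 15 d, in percent of the starting material charged

Partner enters both steps that consume it at first order, so it cancels from their ratio, and at 1.20 equiv it leaves starting material as the limiting reagent. I then turned constants into times. The forward opening step has a half-life of 0.39 h with the whole catalyst counted, shorter than the 0.21 d of the uncatalysed step at charged amounts, so I held the open intermediate in equilibrium with starting material, whose concentration I call A. With κ the first equilibrium constant and c the charge, A begins, once opening has equilibrated, at Ā = c/(1+κ) = 0.293 M. The portions worried me, but the last arrives after 1.67 h, which is shorter than that uncatalysed half-life, and I let it pass.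

With the second catalyst fully bound, the two product steps run equally fast at the crossover concentration A*, the rate constant to target times the second catalyst charged, over the uncatalysed rate constant: 0.0202 M. Ā stands 14.5 times above it, which suggests a target share of 6.45%. But A falls, and the ratio improves as it does; integrating gives 18.9%. That was too generous. Binding of the second catalyst is half complete at A = 0.0410 M, higher than A*, so the tail, where the gain lies, runs with second catalyst largely unbound. Writing a for the product of both equilibrium constants, the integral becomes (1+κ)(A*/c) ln(1 + aĀ/(1 + aA*)). I committed to 12.1% target and the remainder, 87.9%, as uncatalysed product. The forecast gave 12% (11% to 13%) and 87.9% (86.5% to 89%), noting that “both paths consume the partner at first order”.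

The flask gave 11.2% target and 88.8% uncatalysed product at 15.0 d; at 0.0694 d, its 62.6% of starting material stood 15.2 times above A* scaled by the 79.7% of second catalyst held as catalyst intermediate, and at 0.317 d the uncatalysed step still used partner 10 times as fast as the step to target. In the neighbour flask with 0.06 mol% of second catalyst, A* is 0.0121 M, the same integral gives 7.74%, and that flask held 7.12% target.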